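**Plan**

- Retrosynthesis: the C3 O‑methyl group and three protecting groups (two benzyl ethers on ring B, the 5‑O‑methyl on ring A) are removed first. Ring C is then cut at C3–C4, the open dialdehyde at the O1–C2 ether bond, the ring B half at C2–C1' (arene plus glyoxylate) and the ring A half at its formyl C–C bond.
- Enabling feature: C4, the aryl ketone carbon on ring A, is bonded directly to C3, a carbinol‑level carbon. Ring C therefore holds an α‑ketol that maps onto the union of two formyl carbons, one with reversed polarity. C2 is benzylic, oxygen‑bearing and, in the open form, α to a formyl group, so it is configurationally mobile.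
- Forward order: rings A and B are bought as arenes. A ring A salicylaldehyde and a ring B mandelate are joined through O1–C2, both side arms are brought to the aldehyde level, and ring C, the only ring made, closes last by C3–C4 bond formation. Methylation of the 3‑hydroxyl, hydrogenolysis and one chelation‑directed demethylation finish the route.
- Stereochemistry: C2 and C3 both arise in the ring closure. A chiral aminoindanol triazolium carbene consumes one of the two rapidly interconverting C2 epimers of the racemic dialdehyde (dynamic kinetic resolution) and fixes C3 trans to the aryl group. No later step uses enolising conditions.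

Key step: step 7

Remark: the sense of induction of the triazolium salt cannot be read from precedent for this substrate. The enantiomer of the salt is chosen so that it leads to the (2R,3R) series. The mandelate, the aryl ether, the diol and the dialdehyde are racemates by design.

**Route**

Step 1
Reactants: 1 3,4,5-trimethoxyphenol
Product: 2 2-hydroxy-4,5,6-trimethoxybenzaldehyde
Conditions: MgCl2, Et3N, (CH2O)n, MeCN, reflux; then 1 M HCl
Reagents that add atoms: paraformaldehyde (as formaldehyde), C=O
Why: Magnesium‑mediated ortho‑formylation of a phenol (Casnati–Skattebøl reaction); the two ortho carbons are equivalent and the para position is blocked, so a single salicylaldehyde should form after hydride transfer to a second formaldehyde.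

Step 2
Reactants: 3 methoxyhydroquinone (2-methoxybenzene-1,4-diol)
Product: 4 1,4-bis(benzyloxy)-2-methoxybenzene
Conditions: BnBr, K2CO3, DMF, 60 °C, Ar
Reagents that add atoms: benzyl bromide, BrCc1ccccc1
Why: Twofold Williamson ether synthesis; benzyl ethers should survive Lewis acid at low temperature, hydride, periodinane and carbene catalysis and leave by hydrogenolysis at the end.

Step 3
Reactants: 4 1,4-bis(benzyloxy)-2-methoxybenzene; 5 ethyl glyoxylate
Product: 6 ethyl (±)-2-[2,5-bis(benzyloxy)-4-methoxyphenyl]-2-hydroxyacetate
Conditions: SnCl4, CH2Cl2, −78 °C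
Reagents that add atoms: none
Why: Friedel–Crafts hydroxyalkylation of an electron‑rich arene by Lewis‑acid‑activated glyoxylate; the carbon para to the methoxy group and ortho to a benzyloxy group is the most nucleophilic site, the tin‑bound product alkoxide should resist a second arylation at low temperature, and the new stereocentre is deliberately racemic.

Step 4
Reactants: 6 ethyl (±)-2-[2,5-bis(benzyloxy)-4-methoxyphenyl]-2-hydroxyacetate; 2 2-hydroxy-4,5,6-trimethoxybenzaldehyde
Product: 7 ethyl (±)-2-[2,5-bis(benzyloxy)-4-methoxyphenyl]-2-(2-formyl-3,4,5-trimethoxyphenoxy)acetate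
Conditions: PPh3, DIAD, THF, 0 °C to rt
Reagents that add atoms: none
Why: Mitsunobu etherification of a secondary α‑hydroxy ester with an acidic phenol forms the O1–C2 bond under neutral conditions, avoiding the base that would let the α‑aryloxy ester enolate attack the ortho formyl group; configuration at C2 is of no concern here.

Step 5
Reactants: 7 ethyl (±)-2-[2,5-bis(benzyloxy)-4-methoxyphenyl]-2-(2-formyl-3,4,5-trimethoxyphenoxy)acetate
Product: 8 (±)-2-[2,5-bis(benzyloxy)-4-methoxyphenyl]-2-[2-(hydroxymethyl)-3,4,5-trimethoxyphenoxy]ethan-1-ol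
Conditions: LiAlH4, THF, 0 °C; then H2O
Reagents that add atoms: none
Why: Hydride reduction with LiAlH4 takes ester and aldehyde to the alcohol level together, so no protecting group is needed to tell the two carbonyl groups apart; the ethers are inert.

Step 6
Reactants: 8 (±)-2-[2,5-bis(benzyloxy)-4-methoxyphenyl]-2-[2-(hydroxymethyl)-3,4,5-trimethoxyphenoxy]ethan-1-ol
Product: 9 (±)-2-[1-[2,5-bis(benzyloxy)-4-methoxyphenyl]-2-oxoethoxy]-4,5,6-trimethoxybenzaldehyde
Conditions: Dess–Martin periodinane, pyridine, CH2Cl2, 0 °C to rt; crude product used at once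
Reagents that add atoms: none
Why: Dess–Martin oxidation of the primary and the benzylic alcohol under buffered conditions at or below room temperature should leave the enolisable α‑aryloxy aldehyde intact long enough for immediate use.

Step 7
Reactants: 9 (±)-2-[1-[2,5-bis(benzyloxy)-4-methoxyphenyl]-2-oxoethoxy]-4,5,6-trimethoxybenzaldehyde
Product: 10 (2R,3R)-2-[2,5-bis(benzyloxy)-4-methoxyphenyl]-3-hydroxy-5,6,7-trimethoxychroman-4-one
Conditions: the appropriate enantiomer of cis-2-(pentafluorophenyl)-5a,10b-dihydro-4H,6H-indeno[2,1-b][1,2,4]triazolo[4,3-d][1,4]oxazin-2-ium tetrafluoroborate (10 mol %), iPr2NEt, toluene, rt, Ar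
Reagents that add atoms: none
Why: Proposed new method: the triazolylidene freed by the amine adds to the non‑enolisable ring A aldehyde, proton transfer gives the Breslow enaminol (an acyl anion equivalent at C4), this carbon attacks the aliphatic formyl carbon (C3) and collapse of the adduct releases the carbene, leaving the C4 ketone and the C3 carbinol; the closest known reaction type is the carbene‑catalysed intramolecular crossed benzoin of salicylaldehyde‑derived keto aldehydes to 3‑hydroxychroman‑4‑ones, joined to carbene‑catalysed benzoin and aldol reactions run as dynamic kinetic resolutions of base‑labile α‑stereocentres. Ring C closes in the 6‑exo‑trig mode onto the formyl group. C3 is set by the catalyst, whose aminoindanol backbone shields one face of the enaminol so that the formyl group is met from one side only, and C2 is set by dynamic kinetic resolution, because the benzylic, aryloxy‑bearing α‑carbon of the aliphatic aldehyde epimerises through its enol under iPr2NEt faster than the ring closes and only the R epimer fits a chair‑like transition state with the ring B aryl group pseudo‑equatorial and trans to the forming C3–O bond. The step needs donor–acceptor chemoselectivity (ring A aldehyde as acyl anion, aliphatic aldehyde as electrophile), which the substrate supports through the α,α‑disubstituted and therefore crowded surroundings of the aliphatic formyl group, slow to give a Breslow intermediate, and through the inductive activation of that carbonyl by the α‑aryloxy group. It also needs trans diastereoselectivity and enantioselectivity, which rest on the matched pairing of catalyst and C2 epimer and are backed by the thermodynamic preference for the 2,3‑diequatorial chromanone.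

Step 8
Reactants: 10 (2R,3R)-2-[2,5-bis(benzyloxy)-4-methoxyphenyl]-3-hydroxy-5,6,7-trimethoxychroman-4-one
Product: 11 (2R,3R)-2-[2,5-bis(benzyloxy)-4-methoxyphenyl]-3,5,6,7-tetramethoxychroman-4-one
Conditions: MeI, Ag2O, 4 Å MS, CH2Cl2, rt, dark
Reagents that add atoms: iodomethane, CI
Why: Purdie methylation of the only free hydroxyl, a secondary α‑hydroxy ketone; the near‑neutral silver‑assisted alkylation should avoid the enolate that would open ring C by β‑elimination of the O1 phenoxide or epimerise C3.

Step 9
Reactants: 11 (2R,3R)-2-[2,5-bis(benzyloxy)-4-methoxyphenyl]-3,5,6,7-tetramethoxychroman-4-one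
Product: 12 (2R,3R)-2-(2,5-dihydroxy-4-methoxyphenyl)-3,5,6,7-tetramethoxychroman-4-one
Conditions: H2 (1 atm), Pd/C, EtOAc, rt
Reagents that add atoms: none
Why: Catalytic hydrogenolysis of the two aryl benzyl ethers; the chromanone carbonyl, the C2–O1 bond and the methyl ethers are not expected to react at ambient pressure, and the hydroquinone formed is kept under inert gas.

Step 10
Reactants: 12 (2R,3R)-2-(2,5-dihydroxy-4-methoxyphenyl)-3,5,6,7-tetramethoxychroman-4-one
Product: 13 (2R,3R)-2-(2,5-dihydroxy-4-methoxyphenyl)-5-hydroxy-3,6,7-trimethoxychroman-4-one (CNP0257825.1)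
Conditions: BCl3, CH2Cl2, −20 to 0 °C, Ar; then H2O
Reagents that add atoms: none
Why: Chelation‑controlled O‑demethylation with BCl3; boron bridges the C4 carbonyl and the peri 5‑oxygen so chloride should remove only that methyl group, and the non‑basic conditions leave both stereocentres untouched.

**Compound list**

1 | 3,4,5-trimethoxyphenol | COc1cc(O)cc(OC)c1OC | starting material
2 | 2-hydroxy-4,5,6-trimethoxybenzaldehyde | O=Cc1c(O)cc(OC)c(OC)c1OC | intermediate
3 | methoxyhydroquinone (2-methoxybenzene-1,4-diol) | COc1cc(O)ccc1O | starting material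
4 | 1,4-bis(benzyloxy)-2-methoxybenzene | COc1cc(OCc2ccccc2)ccc1OCc1ccccc1 | intermediate
5 | ethyl glyoxylate | CCOC(=O)C=O | starting material
6 | ethyl (±)-2-[2,5-bis(benzyloxy)-4-methoxyphenyl]-2-hydroxyacetate (racemate) | CCOC(=O)C(O)c1cc(OCc2ccccc2)c(OC)cc1OCc1ccccc1 | intermediate
7 | ethyl (±)-2-[2,5-bis(benzyloxy)-4-methoxyphenyl]-2-(2-formyl-3,4,5-trimethoxyphenoxy)acetate (racemate) | CCOC(=O)C(Oc1cc(OC)c(OC)c(OC)c1C=O)c1cc(OCc2ccccc2)c(OC)cc1OCc1ccccc1 | intermediate
8 | (±)-2-[2,5-bis(benzyloxy)-4-methoxyphenyl]-2-[2-(hydroxymethyl)-3,4,5-trimethoxyphenoxy]ethan-1-ol (racemate) | OCC(Oc1cc(OC)c(OC)c(OC)c1CO)c1cc(OCc2ccccc2)c(OC)cc1OCc1ccccc1 | intermediate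
9 | (±)-2-[1-[2,5-bis(benzyloxy)-4-methoxyphenyl]-2-oxoethoxy]-4,5,6-trimethoxybenzaldehyde (racemate, epimers interconvert; the R epimer is consumed) | O=CC(Oc1cc(OC)c(OC)c(OC)c1C=O)c1cc(OCc2ccccc2)c(OC)cc1OCc1ccccc1 | intermediate
10 | (2R,3R)-2-[2,5-bis(benzyloxy)-4-methoxyphenyl]-3-hydroxy-5,6,7-trimethoxychroman-4-one | COc1cc(OCc2ccccc2)c([C@H]2Oc3cc(OC)c(OC)c(OC)c3C(=O)[C@@H]2O)cc1OCc1ccccc1 | intermediate
11 | (2R,3R)-2-[2,5-bis(benzyloxy)-4-methoxyphenyl]-3,5,6,7-tetramethoxychroman-4-one | COc1cc(OCc2ccccc2)c([C@H]2Oc3cc(OC)c(OC)c(OC)c3C(=O)[C@@H]2OC)cc1OCc1ccccc1 | intermediate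
12 | (2R,3R)-2-(2,5-dihydroxy-4-methoxyphenyl)-3,5,6,7-tetramethoxychroman-4-one | COc1cc(O)c([C@H]2Oc3cc(OC)c(OC)c(OC)c3C(=O)[C@@H]2OC)cc1O | intermediate
13 | (2R,3R)-2-(2,5-dihydroxy-4-methoxyphenyl)-5-hydroxy-3,6,7-trimethoxychroman-4-one | COc1cc(O)c([C@H]2Oc3cc(OC)c(OC)c(O)c3C(=O)[C@@H]2OC)cc1O | target

**Step count**

Total: 10 steps. Longest linear sequence: 9 steps (3 to 13, steps 2 to 10); step 1 is the convergent branch.

**Steps most likely to fail**

Step 7. The carbene may engage the aliphatic formyl group instead; its Breslow intermediate can expel the ring A phenoxide, an internal redox that ends in an aryl ester. The enol needed for epimerisation may also add to the ring A aldehyde in a five‑membered aldol closure, or the catalyst may discriminate poorly between the C2 epimers and give the cis series with low enantiopurity.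

The fallback uses known chalcone epoxide chemistry; it sets out from 1 and 4 and returns at 10. Compound 1 would be C‑acetylated ortho to the hydroxyl (Ac2O, BF3·OEt2) to 1-(2-hydroxy-4,5,6-trimethoxyphenyl)ethanone F1, and the phenol masked (MOMCl, NaH, DMF) as 1-[2-(methoxymethoxy)-4,5,6-trimethoxyphenyl]ethanone F2. Compound 4 would be formylated para to its methoxy group (POCl3, DMF; Vilsmeier–Haack) to 2,5-bis(benzyloxy)-4-methoxybenzaldehyde F3. Claisen–Schmidt condensation of the two (KOH, EtOH) should give (E)-3-[2,5-bis(benzyloxy)-4-methoxyphenyl]-1-[2-(methoxymethoxy)-4,5,6-trimethoxyphenyl]prop-2-en-1-one F4. Juliá–Colonna epoxidation (poly‑L‑leucine, urea–H2O2, DBU, THF; the D polymer if the sense proves opposite) is expected to give [(2R,3S)-3-[2,5-bis(benzyloxy)-4-methoxyphenyl]oxiran-2-yl][2-(methoxymethoxy)-4,5,6-trimethoxyphenyl]methanone F5. HCl in MeOH–THF would then remove the methoxymethyl group and let the freed phenol open the oxirane at the benzylic carbon with inversion, retaining the carbinol carbon, to give 10.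

Step 6. The first‑formed aldehyde may be trapped by the remaining alcohol as a seven‑membered lactol and oxidised on to a lactone. The trialkoxybenzyl alcohol may ionise under the acetic acid released, and the enolisable aldehyde may be oxidised further at its α‑carbon.

The fallback avoids any oxidation; it sets out from 7 and returns at 9. The ring A aldehyde would be masked (HC(OMe)3, PPTS, MeOH) as ethyl 2-[2,5-bis(benzyloxy)-4-methoxyphenyl]-2-[2-(dimethoxymethyl)-3,4,5-trimethoxyphenoxy]acetate F6. The ester would be reduced to the aldehyde level only (DIBAL‑H, CH2Cl2, −78 °C) to give 2-[2,5-bis(benzyloxy)-4-methoxyphenyl]-2-[2-(dimethoxymethyl)-3,4,5-trimethoxyphenoxy]acetaldehyde F7. The electron‑rich acetal would be hydrolysed just before the carbene step (PPTS, wet acetone, 0 °C) to give 9.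

Step 4. Displacement at the hindered, electron‑rich benzylic carbinol may be sluggish. Alkylation of the azodicarboxylate‑derived hydrazide or of ring carbon may take over because the phenol is tied up in a hydrogen bond to its formyl group.

The fallback replaces the redox condensation by alkylation of a phenoxide with a halide; it sets out from 6 and returns at 7. Compound 6 would be converted (PBr3, CH2Cl2, 0 °C) to ethyl 2-bromo-2-[2,5-bis(benzyloxy)-4-methoxyphenyl]acetate F8, which would be used crude to alkylate 2 (K2CO3, acetone, rt, kept cold enough to hold back the intramolecular aldol) to give 7.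

**Further compounds**

F1 | step 7 | 1-(2-hydroxy-4,5,6-trimethoxyphenyl)ethanone | CC(=O)c1c(O)cc(OC)c(OC)c1OC
F2 | step 7 | 1-[2-(methoxymethoxy)-4,5,6-trimethoxyphenyl]ethanone | CC(=O)c1c(OCOC)cc(OC)c(OC)c1OC
F3 | step 7 | 2,5-bis(benzyloxy)-4-methoxybenzaldehyde | O=Cc1cc(OCc2ccccc2)c(OC)cc1OCc1ccccc1
F4 | step 7 | (E)-3-[2,5-bis(benzyloxy)-4-methoxyphenyl]-1-[2-(methoxymethoxy)-4,5,6-trimethoxyphenyl]prop-2-en-1-one | COCOc1cc(OC)c(OC)c(OC)c1C(=O)/C=C/c1cc(OCc2ccccc2)c(OC)cc1OCc1ccccc1
F5 | step 7 | [(2R,3S)-3-[2,5-bis(benzyloxy)-4-methoxyphenyl]oxiran-2-yl][2-(methoxymethoxy)-4,5,6-trimethoxyphenyl]methanone | COCOc1cc(OC)c(OC)c(OC)c1C(=O)[C@@H]1O[C@H]1c1cc(OCc2ccccc2)c(OC)cc1OCc1ccccc1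
F6 | step 6 | ethyl 2-[2,5-bis(benzyloxy)-4-methoxyphenyl]-2-[2-(dimethoxymethyl)-3,4,5-trimethoxyphenoxy]acetate (racemate) | CCOC(=O)C(Oc1cc(OC)c(OC)c(OC)c1C(OC)OC)c1cc(OCc2ccccc2)c(OC)cc1OCc1ccccc1
F7 | step 6 | 2-[2,5-bis(benzyloxy)-4-methoxyphenyl]-2-[2-(dimethoxymethyl)-3,4,5-trimethoxyphenoxy]acetaldehyde (racemate) | O=CC(Oc1cc(OC)c(OC)c(OC)c1C(OC)OC)c1cc(OCc2ccccc2)c(OC)cc1OCc1ccccc1
F8 | step 4 | ethyl 2-bromo-2-[2,5-bis(benzyloxy)-4-methoxyphenyl]acetate (racemate) | CCOC(=O)C(Br)c1cc(OCc2ccccc2)c(OC)cc1OCc1ccccc1
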